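A curve that bends over tempts you to read a dying catalyst, though falling reagents can bend it too.

| flask | left-handed substrate | right-handed substrate | partner | free catalyst | remark |
|---|---|---|---|---|---|
| grey | 0.55 M | 0.55 M | 0.44 M | 42 mM | run made earlier |
| flask | 0.55 M | 0.55 M | 0.440 M | 28 mM |  |

- grey (time / min: left-handed product / %): 5.00: 1.2; 8.00: 4.0; 12.0: 3.0; 20.0: 6.1; 40.0: 10.9; 60.0: 12.4

(each reading ± 1 percentage point)

- free catalyst is single-handed; left-handed substrate and right-handed substrate are mirror images of each other, charged as a racemate, each of them at the stated concentration
- on the list of suspects stand: partner + free catalyst + left-handed substrate -> free catalyst + left-handed product; partner + free catalyst + right-handed substrate -> free catalyst + right-handed product; partner + free catalyst -> spent catalyst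
- no earlier run changes the charge of free catalyst; that part of a forecast is a guess

1. apparent order in free catalyst when 30% of the left-handed substrate and right-handed substrate together are converted (percent change of the rate of making left-handed product for one percent more free catalyst charged)

The grey run and the flask differ in one charge: free catalyst, 42 mM against 28 mM. Each turnover takes one partner, so partner is the limiting reagent in both, and it allows 40.0% conversion of the two substrates together. Both therefore head for that ceiling as long as free catalyst lasts.

Does the grey bend need catalyst loss? Compare its rate at two moments. From the first 20.0 min to the following stretch, the rate of making left-handed product falls to 0.516 of its early value. If you let the right-handed substrate react alike, the falling c(partner)·c(left-handed substrate) already asks for 0.445, so within their scatter these grey readings do not ask for a loss of catalyst. Moving the two differences one scatter against each other still leaves a surviving share of 0.838.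

On the list of suspects, turnover and death both go with c(partner)·c(free catalyst), so the catalyst lost follows conversion, not the clock, and does not depend on the charge of free catalyst, with the other charges held as they are here. Scaled to 30% conversion, that one-scatter edge is a loss of 9.36 mM, an estimate and not a bound. At fixed conversion the rate follows the free catalyst, so the order is the charge over what is still free, which I call the fixed-conversion order 1.50. I expect the flask between 1 and that figure.

The forecast gives 2, within 1.2 to 5, higher than my figure, and says: “The unmeasured selectivity dominates the uncertainty”.

The flask gives 1.2: at 3.22 h, with 30% converted, 86.7% of the catalyst is free and 13.3% spent, so the rule that gave 1.50 now gives 1.15, and the same loss on the grey charge gives 1.10. partner + free catalyst + left-handed substrate → free catalyst + left-handed product (k = 25.0 M⁻² h⁻¹); partner + free catalyst + right-handed substrate → free catalyst + right-handed product (k = 14.0 M⁻² h⁻¹); partner + free catalyst → spent catalyst (k = 0.200 M⁻¹ h⁻¹)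

Per free catalyst at the charged concentrations, the step to right-handed product runs at 3.4 h⁻¹ and the step to spent catalyst at 0.088 h⁻¹, a ratio of 38.6.

(All runs are calculated on assumed constants.)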